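**Plan**
- Retrosynthesis: the benzyl and ethyl ethers come off last. Ring C is opened at O1–C2 and C3–OH (oxidative chalcone cyclisation), then cut at C3–C4 (styryl addition) and C4–C4a (ortho-formylation).
- Ring A is then split at C8–C8a, C6–C7 and C4a–C8a into a chiral siloxyalkyne and 3-ethoxycyclobutenone; the alkyne is cut at the bond between the stereocentre and the alkynyl carbon.
- Forward: side chain with its stereocentre, then the siloxyalkyne, then ring A by benzannulation, then ring C on the free phenol. Ring B is the phenyl group of a styryl Grignard reagent.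
- Feature used: ring A is a 1,3,5-trioxygenated benzene in which C8 lies between two oxygens and C4a is the only free position ortho to O1. A siloxyalkyne and a 3-alkoxycyclobutenone give exactly this pattern with each oxygen masked differently (OH, OSi, OEt).
- Stereochemistry: the single (R) centre is set by a catalyst-controlled iridium-catalysed allylic alkynylation of a racemic aryl vinyl carbinol and is a spectator in every later step.

Key step: step 6

Assumption: the sense of induction in step 2 is fixed by the ligand antipode; the antipode that gives the (R)-enyne is used (both are available from (R)- or (S)-BINOL) and is to be confirmed by correlation on the first run.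

**Route**

Step 1
Reactants: 1 4-(benzyloxy)-3-methoxybenzaldehyde
Product: 2 rac-1-[4-(benzyloxy)-3-methoxyphenyl]prop-2-en-1-ol
Conditions: CH2=CHMgBr, THF, 0 °C; NH4Cl aq
Reagents that add atoms: vinylmagnesium bromide, C=C[Mg]Br
Why: Grignard 1,2-addition of the vinyl nucleophile to the aldehyde gives the aryl vinyl carbinol, which may be racemic because the next step is enantioconvergent.

Step 2
Reactants: 2 rac-1-[4-(benzyloxy)-3-methoxyphenyl]prop-2-en-1-ol
Product: 3 (R)-{3-[4-(benzyloxy)-3-methoxyphenyl]pent-4-en-1-yn-1-yl}trimethylsilane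
Conditions: [Ir(cod)Cl]2 (4 mol%), BINOL-derived phosphoramidite–olefin ligand [N-(dinaphthodioxaphosphepin-4-yl)dibenz[b,f]azepine] (16 mol%), K[Me3SiC≡CBF3], KHF2, CF3CO2H, n-Bu4NBr, 1,4-dioxane, rt
Reagents that add atoms: potassium trifluoro[(trimethylsilyl)ethynyl]borate, C[Si](C)(C)C#C[B-](F)(F)F.[K+]
Why: This is the iridium-catalysed enantioconvergent allylic alkynylation of racemic branched allylic alcohols with potassium alkynyltrifluoroborates: acid activation ionises either enantiomer of 2 to an allyl-iridium species in which the chiral ligand directs the alkynyl group to the benzylic terminus and to one face, so the (R) centre is set by catalyst control with branched regiochemistry.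

Step 3
Reactants: 3 (R)-{3-[4-(benzyloxy)-3-methoxyphenyl]pent-4-en-1-yn-1-yl}trimethylsilane
Product: 4 (S)-1-(benzyloxy)-2-methoxy-4-(pent-1-en-4-yn-3-yl)benzene
Conditions: AgNO3 (10 mol%), CH2Cl2/MeOH/H2O, rt
Reagents that add atoms: none
Why: Silver-catalysed protodesilylation of a trimethylsilylalkyne runs through a silver acetylide under neutral conditions, so the acidic propargylic, allylic and benzylic C–H is never exposed to base and the configuration is retained (the descriptor becomes S only because the priorities change).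

Step 4
Reactants: 4 (S)-1-(benzyloxy)-2-methoxy-4-(pent-1-en-4-yn-3-yl)benzene
Product: 7 (R)-{[3-(4-(benzyloxy)-3-methoxyphenyl)pent-4-en-1-yn-1-yl]oxy}tri(propan-2-yl)silane, via lithium acetylide 5 (not isolated), via lithium ynolate 6 (not isolated)
Conditions: n-BuLi (1.0 equiv), THF, −78 °C; LiOOt-Bu (from t-BuOOH + LiN(SiMe3)2), −78 → 0 °C; i-Pr3SiOTf, −78 °C; cold NaHCO3 aq
Reagents that add atoms: lithium tert-butyl peroxide (from tert-butyl hydroperoxide), [Li+].CC(C)(C)O[O-]; triisopropylsilyl trifluoromethanesulfonate, CC(C)[Si](OS(=O)(=O)C(F)(F)F)(C(C)C)C(C)C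
Why: Oxygen transfer from lithium tert-butyl peroxide to a lithium acetylide and O-silylation of the resulting ynolate with a bulky silyl triflate is the standard preparation of triisopropylsiloxyalkynes; the sp C–H is removed kinetically, and the negative charge of 5 and of 6 shields the adjacent stereocentre from deprotonation until the cold quench.

Step 5
Reactants: 8 acetone (propan-2-one); 9 ethoxyacetylene
Product: 11 3-ethoxycyclobut-2-en-1-one, via ketene 10 (not isolated)
Conditions: 8 cracked as vapour at ca. 700 °C (hot-tube ketene generator), ketene stream passed into 9 (solution in hexanes diluted with CH2Cl2), −20 → 0 °C; used freshly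
Reagents that add atoms: none
Why: Thermal cracking of acetone delivers ketene with loss of methane, and the [2+2] cycloaddition of ketene with an ynol ether is regiospecific (the nucleophilic alkyne CH bonds to the ketene carbonyl carbon), which is the established preparation of this cyclobutenone.

Step 6
Reactants: 7 (R)-{[3-(4-(benzyloxy)-3-methoxyphenyl)pent-4-en-1-yn-1-yl]oxy}tri(propan-2-yl)silane; 11 3-ethoxycyclobut-2-en-1-one
Product: 16 (R)-2-{1-[4-(benzyloxy)-3-methoxyphenyl]prop-2-en-1-yl}-5-ethoxy-3-[tri(propan-2-yl)silyloxy]phenol, via ethoxyvinylketene 12 (not isolated), via vinylcyclobutenone adduct 13 (not isolated), via dienylketene 14 (not isolated), via cyclohexadienone tautomer 15 (not isolated)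
Conditions: 11 (1.5 equiv, added in portions), toluene, 80–90 °C, Ar
Reagents that add atoms: none
Why: Heat opens 11 by a 4π electrocyclic reaction to vinylketene 12, which undergoes a regiospecific [2+2] cycloaddition with 7 to give 13; the nucleophilic alkyne carbon (the one bearing the stereocentre) bonds to the ketene carbonyl carbon (C8–C8a) and the silyloxy carbon to the ketene α-carbon (C6–C7). A second 4π opening of 13 gives dienylketene 14, which closes ring A by a thermally allowed disrotatory 6π electrocyclisation that re-forms the C4a–C8a bond, and dienone 15 tautomerises to phenol 16. This is the Danheiser benzannulation of a cyclobutenone with a siloxyalkyne, a known route to resorcinol monosilyl ethers; the 3-alkoxy group of the cyclobutenone simply supplies the third oxygen. No stereocentre is created, since the sp3 ring carbon of 13 is lost on aromatisation. The existing (R) centre takes part in no bond-breaking event and should survive because the medium is neutral and aprotic, which excludes a base-mediated shift to an allene. The selectivity needed is regiochemical and is secured by the polarity of the ketene–ynol ether pair, so that the side chain sits between OH and OSi, the ethoxy group is para to it, and one free CH remains ortho to the free OH.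

Step 7
Reactants: 16 (R)-2-{1-[4-(benzyloxy)-3-methoxyphenyl]prop-2-en-1-yl}-5-ethoxy-3-[tri(propan-2-yl)silyloxy]phenol
Product: 18 (R)-3-{1-[4-(benzyloxy)-3-methoxyphenyl]prop-2-en-1-yl}-6-ethoxy-2-hydroxy-4-[tri(propan-2-yl)silyloxy]benzaldehyde, via hydroxymethyl phenol 17 (not isolated)
Conditions: MgCl2, Et3N, (CH2O)n, THF, reflux; NH4Cl aq
Reagents that add atoms: paraformaldehyde (formaldehyde), C=O
Why: In the magnesium-mediated ortho-formylation (Casnati–Skattebøl reaction) formaldehyde is delivered within a magnesium phenoxide, so only the position ortho to the free OH reacts, which here is C4a alone, and the hydroxymethyl intermediate 17 is oxidised to the aldehyde by hydride transfer to a second formaldehyde.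

Step 8
Reactants: 18 (R)-3-{1-[4-(benzyloxy)-3-methoxyphenyl]prop-2-en-1-yl}-6-ethoxy-2-hydroxy-4-[tri(propan-2-yl)silyloxy]benzaldehyde
Product: 20 (R)-4-(benzyloxy)-3-{1-[4-(benzyloxy)-3-methoxyphenyl]prop-2-en-1-yl}-6-ethoxy-2-hydroxybenzaldehyde, via caesium phenoxide 19 (not isolated)
Conditions: CsF, BnBr (1.1 equiv), DMF, 0 °C → rt
Reagents that add atoms: benzyl bromide, BrCc1ccccc1
Why: Fluoride cleaves the aryl silyl ether to the phenoxide para to the formyl group, which is benzylated in the same flask (one-pot desilylation–Williamson etherification) while the other OH, hydrogen-bonded to the aldehyde and hindered, stays free; the benzyl ether is needed because a silyl ether would not survive the alkaline step 11.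

Step 9
Reactants: 20 (R)-4-(benzyloxy)-3-{1-[4-(benzyloxy)-3-methoxyphenyl]prop-2-en-1-yl}-6-ethoxy-2-hydroxybenzaldehyde
Product: 21 (E)-1-{4-(benzyloxy)-3-[(R)-1-(4-(benzyloxy)-3-methoxyphenyl)prop-2-en-1-yl]-6-ethoxy-2-hydroxyphenyl}-3-phenylprop-2-en-1-ol (both carbinol epimers)
Conditions: (E)-PhCH=CHMgBr (2.5 equiv, from (E)-β-bromostyrene and Mg), THF, −40 → 0 °C; NH4Cl aq; used crude
Reagents that add atoms: (E)-styrylmagnesium bromide, Br[Mg]/C=C/c1ccccc1
Why: Grignard 1,2-addition to the salicylaldehyde, after one equivalent of reagent has deprotonated the phenol, gives the allylic benzylic carbinol as an epimer mixture that is of no consequence because the carbinol carbon is oxidised next.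

Step 10
Reactants: 21 (E)-1-{4-(benzyloxy)-3-[(R)-1-(4-(benzyloxy)-3-methoxyphenyl)prop-2-en-1-yl]-6-ethoxy-2-hydroxyphenyl}-3-phenylprop-2-en-1-ol
Product: 22 (E)-1-{4-(benzyloxy)-3-[(R)-1-(4-(benzyloxy)-3-methoxyphenyl)prop-2-en-1-yl]-6-ethoxy-2-hydroxyphenyl}-3-phenylprop-2-en-1-one
Conditions: MnO2 (activated, excess), CH2Cl2, rt
Reagents that add atoms: none
Why: MnO2 oxidises allylic and benzylic alcohols selectively under neutral conditions, and the product is stabilised as a hydrogen-bonded 2'-hydroxychalcone.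

Step 11
Reactants: 22 (E)-1-{4-(benzyloxy)-3-[(R)-1-(4-(benzyloxy)-3-methoxyphenyl)prop-2-en-1-yl]-6-ethoxy-2-hydroxyphenyl}-3-phenylprop-2-en-1-one
Product: 24 7-(benzyloxy)-8-{(R)-1-[4-(benzyloxy)-3-methoxyphenyl]prop-2-en-1-yl}-5-ethoxy-3-hydroxy-2-phenyl-4H-chromen-4-one, via dihydroflavonol 23 (not isolated)
Conditions: 30% H2O2, NaOH aq, MeOH/THF, 0 °C → rt
Reagents that add atoms: hydrogen peroxide, OO
Why: In the Algar–Flynn–Oyamada reaction alkaline H2O2 oxidises the enone, the phenoxide closes ring C at the β-carbon to dihydroflavonol 23, and this is dehydrogenated in the same medium to the flavonol, a course precedented for 2'-hydroxy-4',6'-dialkoxy-3'-alkylchalcones and harmless to the isolated vinyl group.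

Step 12
Reactants: 24 7-(benzyloxy)-8-{(R)-1-[4-(benzyloxy)-3-methoxyphenyl]prop-2-en-1-yl}-5-ethoxy-3-hydroxy-2-phenyl-4H-chromen-4-one
Product: 25 3,5,7-trihydroxy-8-[(R)-1-(4-hydroxy-3-methoxyphenyl)prop-2-en-1-yl]-2-phenyl-4H-chromen-4-one (target)
Conditions: BCl3 (excess), C6HMe5, CH2Cl2, −78 → 0 °C; MeOH
Reagents that add atoms: none
Why: BCl3 with pentamethylbenzene as a cation scavenger cleaves aryl benzyl ethers at low temperature and, by chelation to the C4 carbonyl, the peri 5-ethyl ether, while the unchelated guaiacyl methyl ether, the vinyl group and the stereocentre are left untouched (Lewis acid ether cleavage).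

**Compound list**

1 | 4-(benzyloxy)-3-methoxybenzaldehyde | COc1cc(C=O)ccc1OCc1ccccc1 | starting material
2 | rac-1-[4-(benzyloxy)-3-methoxyphenyl]prop-2-en-1-ol | C=CC(O)c1ccc(OCc2ccccc2)c(OC)c1 | intermediate
3 | (R)-{3-[4-(benzyloxy)-3-methoxyphenyl]pent-4-en-1-yn-1-yl}trimethylsilane | C=C[C@H](c1ccc(OCc2ccccc2)c(OC)c1)C#C[Si](C)(C)C | intermediate
4 | (S)-1-(benzyloxy)-2-methoxy-4-(pent-1-en-4-yn-3-yl)benzene | C=C[C@H](c1ccc(OCc2ccccc2)c(OC)c1)C#C | intermediate
5 | lithium acetylide of 4 [lithium 3-(4-(benzyloxy)-3-methoxyphenyl)pent-4-en-1-yn-1-ide, configuration as in 4] | C=C[C@H](c1ccc(OCc2ccccc2)c(OC)c1)C#C[Li] | intermediate (not isolated)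
6 | lithium (R)-3-[4-(benzyloxy)-3-methoxyphenyl]pent-4-en-1-yn-1-olate | C=C[C@H](c1ccc(OCc2ccccc2)c(OC)c1)C#CO[Li] | intermediate (not isolated)
7 | (R)-{[3-(4-(benzyloxy)-3-methoxyphenyl)pent-4-en-1-yn-1-yl]oxy}tri(propan-2-yl)silane | C=C[C@H](c1ccc(OCc2ccccc2)c(OC)c1)C#CO[Si](C(C)C)(C(C)C)C(C)C | intermediate
8 | acetone (propan-2-one) | CC(C)=O | starting material
9 | ethoxyacetylene (ethoxyethyne) | C#COCC | starting material
10 | ketene (ethenone) | C=C=O | intermediate (not isolated)
11 | 3-ethoxycyclobut-2-en-1-one | CCOC1=CC(=O)C1 | intermediate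
12 | 3-ethoxybuta-1,3-dien-1-one | C=C(OCC)C=C=O | intermediate (not isolated)
13 | 2-{(R)-1-[4-(benzyloxy)-3-methoxyphenyl]prop-2-en-1-yl}-4-(1-ethoxyethenyl)-3-[tri(propan-2-yl)silyloxy]cyclobut-2-en-1-one (both epimers at the ring sp3 carbon) | C=C[C@H](c1ccc(OCc2ccccc2)c(OC)c1)C1=C(O[Si](C(C)C)(C(C)C)C(C)C)C(C(=C)OCC)C1=O | intermediate (not isolated)
14 | (3E)-2-{(R)-1-[4-(benzyloxy)-3-methoxyphenyl]prop-2-en-1-yl}-5-ethoxy-3-[tri(propan-2-yl)silyloxy]hexa-1,3,5-trien-1-one | C=C[C@H](c1ccc(OCc2ccccc2)c(OC)c1)C(=C=O)/C(O[Si](C(C)C)(C(C)C)C(C)C)=C\C(=C)OCC | intermediate (not isolated)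
15 | 2-{(R)-1-[4-(benzyloxy)-3-methoxyphenyl]prop-2-en-1-yl}-5-ethoxy-3-[tri(propan-2-yl)silyloxy]cyclohexa-2,4-dien-1-one | C=C[C@H](c1ccc(OCc2ccccc2)c(OC)c1)C1=C(O[Si](C(C)C)(C(C)C)C(C)C)C=C(OCC)CC1=O | intermediate (not isolated)
16 | (R)-2-{1-[4-(benzyloxy)-3-methoxyphenyl]prop-2-en-1-yl}-5-ethoxy-3-[tri(propan-2-yl)silyloxy]phenol | C=C[C@H](c1ccc(OCc2ccccc2)c(OC)c1)c1c(O)cc(OCC)cc1O[Si](C(C)C)(C(C)C)C(C)C | intermediate
17 | (R)-2-{1-[4-(benzyloxy)-3-methoxyphenyl]prop-2-en-1-yl}-5-ethoxy-6-(hydroxymethyl)-3-[tri(propan-2-yl)silyloxy]phenol (present as its magnesium salt) | C=C[C@H](c1ccc(OCc2ccccc2)c(OC)c1)c1c(O)c(CO)c(OCC)cc1O[Si](C(C)C)(C(C)C)C(C)C | intermediate (not isolated)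
18 | (R)-3-{1-[4-(benzyloxy)-3-methoxyphenyl]prop-2-en-1-yl}-6-ethoxy-2-hydroxy-4-[tri(propan-2-yl)silyloxy]benzaldehyde | C=C[C@H](c1ccc(OCc2ccccc2)c(OC)c1)c1c(O)c(C=O)c(OCC)cc1O[Si](C(C)C)(C(C)C)C(C)C | intermediate
19 | caesium (R)-2-{1-[4-(benzyloxy)-3-methoxyphenyl]prop-2-en-1-yl}-5-ethoxy-4-formyl-3-hydroxyphenolate | C=C[C@H](c1ccc(OCc2ccccc2)c(OC)c1)c1c(O)c(C=O)c(OCC)cc1[O-].[Cs+] | intermediate (not isolated)
20 | (R)-4-(benzyloxy)-3-{1-[4-(benzyloxy)-3-methoxyphenyl]prop-2-en-1-yl}-6-ethoxy-2-hydroxybenzaldehyde | C=C[C@H](c1ccc(OCc2ccccc2)c(OC)c1)c1c(O)c(C=O)c(OCC)cc1OCc1ccccc1 | intermediate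
21 | (E)-1-{4-(benzyloxy)-3-[(R)-1-(4-(benzyloxy)-3-methoxyphenyl)prop-2-en-1-yl]-6-ethoxy-2-hydroxyphenyl}-3-phenylprop-2-en-1-ol (both carbinol epimers) | C=C[C@H](c1ccc(OCc2ccccc2)c(OC)c1)c1c(O)c(C(O)/C=C/c2ccccc2)c(OCC)cc1OCc1ccccc1 | intermediate
22 | (E)-1-{4-(benzyloxy)-3-[(R)-1-(4-(benzyloxy)-3-methoxyphenyl)prop-2-en-1-yl]-6-ethoxy-2-hydroxyphenyl}-3-phenylprop-2-en-1-one | C=C[C@H](c1ccc(OCc2ccccc2)c(OC)c1)c1c(O)c(C(=O)/C=C/c2ccccc2)c(OCC)cc1OCc1ccccc1 | intermediate
23 | 7-(benzyloxy)-8-{(R)-1-[4-(benzyloxy)-3-methoxyphenyl]prop-2-en-1-yl}-5-ethoxy-3-hydroxy-2-phenylchroman-4-one (2,3-trans, both ring diastereomers) | C=C[C@H](c1ccc(OCc2ccccc2)c(OC)c1)c1c(OCc2ccccc2)cc(OCC)c2c1OC(c1ccccc1)C(O)C2=O | intermediate (not isolated)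
24 | 7-(benzyloxy)-8-{(R)-1-[4-(benzyloxy)-3-methoxyphenyl]prop-2-en-1-yl}-5-ethoxy-3-hydroxy-2-phenyl-4H-chromen-4-one | C=C[C@H](c1ccc(OCc2ccccc2)c(OC)c1)c1c(OCc2ccccc2)cc(OCC)c2c(=O)c(O)c(-c3ccccc3)oc12 | intermediate
25 | 3,5,7-trihydroxy-8-[(R)-1-(4-hydroxy-3-methoxyphenyl)prop-2-en-1-yl]-2-phenyl-4H-chromen-4-one | C=C[C@H](c1ccc(O)c(OC)c1)c1c(O)cc(O)c2c(=O)c(O)c(-c3ccccc3)oc12 | target

**Step count**

Total: 12 steps. Longest linear sequence: 11 steps (steps 1–4 and 6–12); step 5 is the one-step side branch.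

**Steps most likely to fail**

Step 6. At the temperature needed to open 11, the ethoxyvinylketene may be lost to dimerisation or to acylation of the product phenol before the hindered siloxyalkyne traps it, and the siloxyalkyne may undergo a 1,3-silyl shift to a silylketene. The fallback generates the same ketene 12 at room temperature by a photochemical Wolff rearrangement. It sets out from siloxyalkyne 7. The partner is made separately: 3-ethoxybut-3-en-2-one F1 (from 1-ethoxyvinyllithium and N-methoxy-N-methylacetamide) is trifluoroacetylated with CF3CO2CH2CF3/LiN(SiMe3)2 to 5-ethoxy-1,1,1-trifluorohex-5-ene-2,4-dione F2, and detrifluoroacetylative diazo transfer (MsN3, Et3N) gives 1-diazo-3-ethoxybut-3-en-2-one F3. Irradiation of F3 with 7 in 1,2-dichloroethane at rt, then warming to 80 °C to finish the ring opening and 6π closure, should follow the same cascade and return to the route at phenol 16.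

Step 4. Proton transfer at the propargylic, allylic and benzylic position during acetylide formation or after silylation would erode the enantiomeric purity or isomerise the enyne to a vinylallene, and oxygen transfer may be incomplete. The fallback reaches the ynolate without a terminal alkyne. It sets out from alcohol 2, which is converted (ClCO2Me, pyridine) into rac-1-[4-(benzyloxy)-3-methoxyphenyl]prop-2-en-1-yl methyl carbonate F4. Asymmetric allylic alkylation with NaCH(CO2Me)2 under Mo(CO)6 and a chiral trans-N,N'-(cyclohexane-1,2-diyl)bis(pyridine-2-carboxamide) ligand (THF, 65 °C), a dynamic process in which both enantiomers of the branched carbonate converge on the branched product, gives dimethyl (S)-2-{1-[4-(benzyloxy)-3-methoxyphenyl]prop-2-en-1-yl}propanedioate F5. Krapcho demethoxycarbonylation (LiCl, wet DMSO, heat) gives methyl (R)-3-[4-(benzyloxy)-3-methoxyphenyl]pent-4-enoate F6, whose stereocentre is now β to the carbonyl and no longer acidic. Double α-bromination (LiN(SiMe3)2 then BrCCl2CCl2Br, twice) gives methyl (R)-3-[4-(benzyloxy)-3-methoxyphenyl]-2,2-dibromopent-4-enoate F7. Double bromine–lithium exchange with t-BuLi (THF, −78 → 0 °C) expels LiOMe and gives lithium ynolate 6, where the route is rejoined; silylation with i-Pr3SiOTf as in step 4 gives 7.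

Step 11. Under alkaline peroxide the chalcone may close through its α-carbon to an aurone, a course favoured by the 6'-alkoxy group, or suffer oxidative cleavage. The fallback builds ring C at the 1,3-diketone level with the 3-oxygen already in place. It sets out from aldehyde 20. Aldol addition of the lithium enolate of 2-(benzyloxy)-1-phenylethan-1-one (LiN(SiMe3)2, 2.2 equiv, THF, −78 °C) gives 2-(benzyloxy)-3-{4-(benzyloxy)-3-[(R)-1-(4-(benzyloxy)-3-methoxyphenyl)prop-2-en-1-yl]-6-ethoxy-2-hydroxyphenyl}-3-hydroxy-1-phenylpropan-1-one F8. MnO2 oxidation of the benzylic alcohol gives 2-(benzyloxy)-1-{4-(benzyloxy)-3-[(R)-1-(4-(benzyloxy)-3-methoxyphenyl)prop-2-en-1-yl]-6-ethoxy-2-hydroxyphenyl}-3-phenylpropane-1,3-dione F9. Acid-catalysed cyclodehydration (TsOH cat., toluene, 40 °C), as in the classical flavone synthesis from Baker–Venkataraman diketones, gives 3,7-bis(benzyloxy)-8-{(R)-1-[4-(benzyloxy)-3-methoxyphenyl]prop-2-en-1-yl}-5-ethoxy-2-phenyl-4H-chromen-4-one F10. BCl3/C6HMe5 as in step 12 then removes the three benzyl groups and the peri ethyl group and rejoins the route at target 25.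

**Further compounds**

F1 | step 6 | 3-ethoxybut-3-en-2-one | C=C(OCC)C(C)=O
F2 | step 6 | 5-ethoxy-1,1,1-trifluorohex-5-ene-2,4-dione | C=C(OCC)C(=O)CC(=O)C(F)(F)F
F3 | step 6 | 1-diazo-3-ethoxybut-3-en-2-one | C=C(OCC)C(=O)C=[N+]=[N-]
F4 | step 4 | rac-1-[4-(benzyloxy)-3-methoxyphenyl]prop-2-en-1-yl methyl carbonate | C=CC(OC(=O)OC)c1ccc(OCc2ccccc2)c(OC)c1
F5 | step 4 | dimethyl (S)-2-{1-[4-(benzyloxy)-3-methoxyphenyl]prop-2-en-1-yl}propanedioate | C=C[C@H](c1ccc(OCc2ccccc2)c(OC)c1)C(C(=O)OC)C(=O)OC
F6 | step 4 | methyl (R)-3-[4-(benzyloxy)-3-methoxyphenyl]pent-4-enoate | C=C[C@H](c1ccc(OCc2ccccc2)c(OC)c1)CC(=O)OC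
F7 | step 4 | methyl (R)-3-[4-(benzyloxy)-3-methoxyphenyl]-2,2-dibromopent-4-enoate | C=C[C@H](c1ccc(OCc2ccccc2)c(OC)c1)C(Br)(Br)C(=O)OC
F8 | step 11 | 2-(benzyloxy)-3-{4-(benzyloxy)-3-[(R)-1-(4-(benzyloxy)-3-methoxyphenyl)prop-2-en-1-yl]-6-ethoxy-2-hydroxyphenyl}-3-hydroxy-1-phenylpropan-1-one (diastereomer mixture) | C=C[C@H](c1ccc(OCc2ccccc2)c(OC)c1)c1c(O)c(C(O)C(OCc2ccccc2)C(=O)c2ccccc2)c(OCC)cc1OCc1ccccc1
F9 | step 11 | 2-(benzyloxy)-1-{4-(benzyloxy)-3-[(R)-1-(4-(benzyloxy)-3-methoxyphenyl)prop-2-en-1-yl]-6-ethoxy-2-hydroxyphenyl}-3-phenylpropane-1,3-dione | C=C[C@H](c1ccc(OCc2ccccc2)c(OC)c1)c1c(O)c(C(=O)C(OCc2ccccc2)C(=O)c2ccccc2)c(OCC)cc1OCc1ccccc1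
F10 | step 11 | 3,7-bis(benzyloxy)-8-{(R)-1-[4-(benzyloxy)-3-methoxyphenyl]prop-2-en-1-yl}-5-ethoxy-2-phenyl-4H-chromen-4-one | C=C[C@H](c1ccc(OCc2ccccc2)c(OC)c1)c1c(OCc2ccccc2)cc(OCC)c2c(=O)c(OCc3ccccc3)c(-c3ccccc3)oc12
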